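## Analysis of the target

Guangsangon N (20) is built on a 1-methylcyclohexene (ring A, numbered here C1(CH3)=C2H–C3–C4–C5–C6H2). It carries a resorcinol ring (ring B) on C3, a 2,4-dihydroxybenzoyl group (ring E) on C4 and a 2,4-dihydroxyphenyl group (ring F) on C5. Ring B is substituted once more, meta to its bond to C3 and next to one of its hydroxyls, by C2 of a 7-hydroxychroman-4-one (pyranone ring C with O1, C2, C3, C4, fused to benzo ring D). There are four stereocentres: C3 (R), C4 (R) and C5 (S) of ring A are contiguous and all-trans, so all three substituents can be equatorial, while C2 (S) of ring C lies beyond ring B, too far for ring A to relay anything to it. The sensitive points are the seven phenols, the trisubstituted C1=C2 alkene (no hydrogenolysis; an ortho-hydroxyl of ring B can add across it in hot strong acid), the enolisable C4–H (harmless, all-trans being the thermodynamic arrangement) and above all C2 of ring C. That centre epimerises by retro-oxa-Michael opening to the 2'-hydroxychalcone under base and is further labilised by the ortho and para oxygens of ring B. The synthesis is hard because ring A must be made as one enantiomer with the exo-type trans,trans relationship, and the chromanone centre must be set late, by reagent control alone, and never meet base afterwards. The strategy rests on the O1–C2 bond: it is β to the C4 carbonyl and its oxygen sits ortho to that carbonyl on ring D, the retron of a phenol conjugate addition as in the chalcone-to-flavanone isomerisation.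

(The systematic names below number ring A from the carbon bonded to ring B, so C3, C4, C5 of this discussion appear there as C1, C6, C5.)

## Retrosynthetic reasoning

**20 ⇒ 17.** The last operation is chosen to be purely acidic. 20 is traced back to 17, the tert-butyl 3-carboxylate of the chromanone with all seven phenols as methoxymethyl ethers. Acid in an alcohol solvent removes the ethers (giving 18) and the ester (giving keto acid 19), which decarboxylates. No skeletal bond is made here; the gain is that the labile C2 never meets a base once it exists.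

**17 ⇒ 16.** The O1–C2 bond of ring C is cut, giving the alkylidene β-keto ester 16 with one free phenol on ring D. This bond is chosen because it is the only one whose formation creates the remote stereocentre, closes ring C and can be steered by a bifunctional cinchona-alkaloid-derived thiourea. The ester on C3 is a deliberate passenger: it makes the alkene a better acceptor and gives the catalyst a second binding point. The forward reaction must add the phenol to one face of the alkene faster than the uncatalysed closure.

**16 ⇒ 12 + 15.** The Cα=Cβ double bond (future C2–C3 of ring C) is cut by a retro-Knoevenagel step into the core aldehyde 12 and the aroylacetate 15. This places the chromanone carbons on the core in one mild condensation. The formyl group on ring B is the only functional handle the core needs.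

**15 ⇒ 14 ⇒ 13.** The C–C bond between the ketone carbon and the methylene of 15 is cut (retro-Claisen) to the salicylate ester 14 and a two-carbon tert-butyl ester enolate. 14 comes from 13 by etherifying only the non-chelated 4-hydroxyl, which leaves the phenol needed in the key step free.

**12 ⇒ 11 ⇒ 10 + 5.** 12 is 11 with its last phenol capped. In 11 the bonds C3–C4 and C5–C6 of ring A are cut together, a retro-[4+2] to the 2'-hydroxychalcone 10 and the aryl diene 5. These two bonds are chosen because one cycloaddition then sets all three ring A centres. The E alkene of 10 gives C4/C5 trans, the exo approach gives C3/C4 trans, and a chiral boron promoter bound to the free 2'-hydroxyl and carbonyl of 10 selects the face. Making ring A before ring C keeps the Lewis acid and the later phenoxide alkylation away from the labile chromanone centre.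

**10 ⇒ 7 + 9; 7 ⇐ 6; 9 ⇐ 8.** The enone double bond of 10 is cut by a retro-aldol condensation into ketone 7 and aldehyde 9. 7 keeps its chelated 2-hydroxyl free on purpose, and 9 is fully protected.

**5 ⇒ 2 + 4; 2 ⇐ 1; 4 ⇐ 3.** The aryl–vinyl bond of 5 is cut to the aryl bromide 2 and the dienylboronate 4. The formyl group is already in place in 1, so ring B needs no later functionalisation. 4 comes from hydroboration of the enyne 3.

## Alternatives that were turned down

**Alternative 1:** Ring A is cut at C4–C5 and C1–C6 into the 3-aroyl-6-methyl-2-pyrone A2 and the styrene A3. In the forward step a Cu(OTf)2–bis(oxazoline) complex binds the 1,3-dicarbonyl unit of A2, A3 adds across pyrone C3 and C6 in an inverse-demand [4+2], and the bridged lactone decarboxylates on warming to the dienyl ketone A1 with C5 set.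
- For: two-point binding is ideal for this Lewis acid class, and the chiral source is catalytic. That is stronger than the stoichiometric chiral borate of step 7.
- Against: A1 holds only one of the three ring A centres, and its conjugated diene can shift hydrogen or aromatise. Ring B must then be added to C3 of a cross-conjugated dienone, where 1,6-addition at C1 competes, and must enter cis to the C5 aryl group against the steric bias. C4 needs a separate controlled protonation.
- Comparison: the chosen route gives up catalyst economy in ring A, but builds ring A in one cycloaddition at the right oxidation level and reserves its key step for the labile chromanone centre, which Alternative 1 leaves open.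

**Alternative 2:** Ring A is cut at C2–C3 and C6–C1 into the 3-arylcyclobutanone A5 and propyne A6. Ni(cod)2 with a chiral phosphine couples carbonyl and alkyne oxidatively, β-carbon elimination opens one enantiotopic acyl–CH2 bond, and reductive elimination gives the cyclohexenone A4 with C5 set.
- For: the step is catalytic and fully atom-economic, and A5 is simple; on both counts it beats the cycloaddition used here.
- Against: A4 again carries one stereocentre. C4 needs an aroylation. Ring B must be added to the carbonyl carbon and the oxygen removed without moving the C1=C2 bond, with C3 ending cis to C5 — a 1,2-addition and deoxygenation sequence with allylic transposition and stereochemical risk, run with strong organometallics next to an aryl ketone.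
- Comparison: the chosen route is shorter and convergent, and brings in all three ring A substituents together.

**Alternative 3:** Ring A is cut at C3–C4 and C2–C3. C3 comes from the aryl aldehyde A8, and the chain A9 carries a silyl enol ether (C4) and a vinylsilane (C2). BF3·OEt2 triggers a Mukaiyama aldol addition, the benzylic oxygen ionises, and the vinylsilane attacks the cation at its silicon-bearing carbon to give A7.
- For: two bonds and the ring form in one operation, and a chair-like closure should place all three substituents equatorial. On relative configuration this is as strong as or stronger than the exo/endo question of step 7, and the bromide is a handle for the formyl group.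
- Against: the absolute configuration must already be in A9, which needs its own asymmetric synthesis. The stabilised cation can be diverted by the electron-rich benzyl ether rings. Benzyl ethers cannot be removed at the end without hydrogenating C1=C2 or cleaving the benzylic C2–O1 bond. Turning the bromide into an aldehyde next to an aryl ketone costs further steps.
- Comparison: the chosen route offers absolute and relative control in one step, protecting groups that leave under the acidic conditions the chromanone tolerates, and a shorter sequence.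

Key step: step 12

Assumptions: (S)-VANOL is written as the antipode that leads to the (1R,5S,6R) adduct, and if the sense of induction proves opposite, (R)-VANOL is used with no other change; the thiourea pseudoenantiomer that leads to (2S) at the chromanone is assigned by a test reaction; 16 is taken to be the E isomer.

## Route

Step 1
Reactants: 1 5-bromo-2,4-dihydroxybenzaldehyde
Product: 2 5-bromo-2,4-bis(methoxymethoxy)benzaldehyde
Conditions: MOMCl (3 equiv), K2CO3 (4 equiv), acetone, reflux
Reagents that add atoms: chloromethyl methyl ether, COCCl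
Why: Williamson-type O-alkylation of both phenols; excess reagent and heat also convert the hydrogen-bonded 2-hydroxyl, and the aldehyde and aryl bromide are inert.

Step 2
Reactants: 3 2-methylbut-1-en-3-yne
Product: 4 (E)-4,4,5,5-tetramethyl-2-(3-methylbuta-1,3-dien-1-yl)-1,3,2-dioxaborolane
Conditions: HBpin (1.05 equiv), Cp2Zr(H)Cl (5 mol%), Et3N (10 mol%), neat, sealed tube, 60 °C
Reagents that add atoms: pinacolborane, CC1(C)OBOC1(C)C
Why: Zirconium-catalysed hydroboration of a terminal alkyne; syn, anti-Markovnikov B–H addition gives the E-alkenylboronate, and the 1,1-disubstituted alkene reacts much more slowly.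

Step 3
Reactants: 2 5-bromo-2,4-bis(methoxymethoxy)benzaldehyde; 4 (E)-4,4,5,5-tetramethyl-2-(3-methylbuta-1,3-dien-1-yl)-1,3,2-dioxaborolane
Product: 5 5-[(1E)-3-methylbuta-1,3-dien-1-yl]-2,4-bis(methoxymethoxy)benzaldehyde
Conditions: Pd(dppf)Cl2 (5 mol%), K2CO3 (3 equiv), 1,4-dioxane/H2O (4:1), 85 °C
Reagents that add atoms: none
Why: Suzuki–Miyaura coupling of an aryl bromide with an alkenylboronate, with retention of the E geometry; the non-enolisable aldehyde and the acetal ethers tolerate aqueous carbonate.

Step 4
Reactants: 6 2,4-dihydroxyacetophenone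
Product: 7 1-[2-hydroxy-4-(methoxymethoxy)phenyl]ethan-1-one
Conditions: MOMCl (1.1 equiv), K2CO3 (1.5 equiv), acetone, 25 °C
Reagents that add atoms: chloromethyl methyl ether, COCCl
Why: Selective Williamson-type alkylation of the free 4-hydroxyl; the 2-hydroxyl is held in a hydrogen bond to the ketone and is kept for boron binding in step 7.

Step 5
Reactants: 8 2,4-dihydroxybenzaldehyde
Product: 9 2,4-bis(methoxymethoxy)benzaldehyde
Conditions: MOMCl (3 equiv), K2CO3 (4 equiv), acetone, reflux
Reagents that add atoms: chloromethyl methyl ether, COCCl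
Why: Exhaustive Williamson-type O-alkylation, as in step 1.

Step 6
Reactants: 7 1-[2-hydroxy-4-(methoxymethoxy)phenyl]ethan-1-one; 9 2,4-bis(methoxymethoxy)benzaldehyde
Product: 10 (2E)-3-[2,4-bis(methoxymethoxy)phenyl]-1-[2-hydroxy-4-(methoxymethoxy)phenyl]prop-2-en-1-one
Conditions: KOH (aq. 50%), EtOH, 25 °C
Reagents that add atoms: none
Why: Claisen–Schmidt condensation with E1cB dehydration to the E-enone; as its phenoxide in hydroxide the 2'-hydroxychalcone does not close to the flavanone.

Step 7
Reactants: 10 (2E)-3-[2,4-bis(methoxymethoxy)phenyl]-1-[2-hydroxy-4-(methoxymethoxy)phenyl]prop-2-en-1-one; 5 5-[(1E)-3-methylbuta-1,3-dien-1-yl]-2,4-bis(methoxymethoxy)benzaldehyde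
Product: 11 5-{(1R,5S,6R)-5-[2,4-bis(methoxymethoxy)phenyl]-6-[2-hydroxy-4-(methoxymethoxy)benzoyl]-3-methylcyclohex-2-en-1-yl}-2,4-bis(methoxymethoxy)benzaldehyde (all-trans)
Conditions: (S)-VANOL, BH3·THF, AcOH (1.2 equiv each), THF, 25 °C, then evaporation; 10, THF, 25 °C; 5 (1.5 equiv), 25 → 40 °C; aq. NaHCO3
Reagents that add atoms: none
Why: Chiral boron Lewis acid-promoted Diels–Alder reaction of a 2'-hydroxychalcone, the established way to mulberry-type adducts: 10 binds boron through its phenol and carbonyl oxygens as an s-cis chelate, which activates the enone and lets the vaulted biaryl ligand shield one face. Suprafacial addition keeps C4/C5 trans, the ligand fixes their absolute configuration, the exo transition state (bulky borate turned away from the diene aryl group) sets C3 trans to C4, and the larger HOMO coefficient at the CH2 end of 5 gives the C5–C6 and C3–C4 bonds.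

Step 8
Reactants: 11 the all-trans cycloadduct with one free phenol
Product: 12 5-{(1R,5S,6R)-6-[2,4-bis(methoxymethoxy)benzoyl]-5-[2,4-bis(methoxymethoxy)phenyl]-3-methylcyclohex-2-en-1-yl}-2,4-bis(methoxymethoxy)benzaldehyde
Conditions: NaH (1.1 equiv), MOMCl (1.3 equiv), DMF, 0 °C
Reagents that add atoms: chloromethyl methyl ether, COCCl
Why: O-alkylation of the remaining chelated phenol as its sodium phenoxide; one equivalent of hydride avoids enolate chemistry at C4, where all-trans is in any case the thermodynamic arrangement.

Step 9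
Reactants: 13 methyl 2,4-dihydroxybenzoate
Product: 14 methyl 2-hydroxy-4-(methoxymethoxy)benzoate
Conditions: MOMCl (1.1 equiv), K2CO3 (1.5 equiv), acetone, 25 °C
Reagents that add atoms: chloromethyl methyl ether, COCCl
Why: Selective Williamson-type alkylation of the non-chelated 4-hydroxyl, as in step 4.

Step 10
Reactants: 14 methyl 2-hydroxy-4-(methoxymethoxy)benzoate
Product: 15 tert-butyl 3-[2-hydroxy-4-(methoxymethoxy)phenyl]-3-oxopropanoate
Conditions: tert-butyl acetate (3.2 equiv), LiN(SiMe3)2 (4.2 equiv), THF, −78 °C; 14, −78 → 0 °C; AcOH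
Reagents that add atoms: tert-butyl acetate, CC(=O)OC(C)(C)C
Why: Crossed Claisen condensation of the lithium ester enolate with the aryl methyl ester; excess base covers the phenol and the acidic product, and the tert-butyl group suppresses self-condensation.

Step 11
Reactants: 12 the fully protected core aldehyde; 15 tert-butyl 3-[2-hydroxy-4-(methoxymethoxy)phenyl]-3-oxopropanoate
Product: 16 tert-butyl (2E)-3-{5-[(1R,5S,6R)-6-[2,4-bis(methoxymethoxy)benzoyl]-5-[2,4-bis(methoxymethoxy)phenyl]-3-methylcyclohex-2-en-1-yl]-2,4-bis(methoxymethoxy)phenyl}-2-[2-hydroxy-4-(methoxymethoxy)benzoyl]prop-2-enoate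
Conditions: piperidine (20 mol%), AcOH (20 mol%), 4 Å molecular sieves, toluene, 25 °C
Reagents that add atoms: none
Why: Knoevenagel condensation through the iminium pathway with removal of water; the formyl group is the only aldehyde in 12, and reversible amine addition lets the alkene settle as the E isomer (aryl trans to the ester).

Step 12
Reactants: 16 the alkylidene β-keto ester with one free phenol
Product: 17 tert-butyl (2S,3R)-2-{5-[(1R,5S,6R)-6-[2,4-bis(methoxymethoxy)benzoyl]-5-[2,4-bis(methoxymethoxy)phenyl]-3-methylcyclohex-2-en-1-yl]-2,4-bis(methoxymethoxy)phenyl}-7-(methoxymethoxy)-4-oxo-3,4-dihydro-2H-chromene-3-carboxylate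
Conditions: quinidine- or quinine-derived thiourea [N-(3,5-bis(trifluoromethyl)phenyl)-N'-(9-deoxy-epi-quinidin-9-yl or 9-deoxy-epi-quinin-9-yl)thiourea] (10 mol%, pseudoenantiomer chosen for the 2S configuration of 17), toluene, −25 °C; cold filtration through silica gel
Reagents that add atoms: none
Why: The quinuclidine nitrogen of the catalyst deprotonates the single free phenol of 16 while the thiourea N–H bonds hold the 1,3-dicarbonyl unit, so nucleophile and acceptor sit in one chiral pocket. The phenoxide oxygen adds to the β-carbon, forming O1–C2, and the catalyst-bound enolate is protonated at C3. The closest known reaction type is the bifunctional thiourea-catalysed intramolecular oxa-Michael addition of 2-hydroxyaryl alkylidene β-keto esters to 3-carboxyflavanones, the laboratory parallel of chalcone isomerase. Ring C closes in the 6-endo-trig mode. C2 is set by the catalyst, which selects the face of the trisubstituted alkene; C3 is set trans to the aryl group by thermodynamic protonation and is removed in step 13. The step needs face selectivity over the uncatalysed closure and reaction at one phenol only: the bulky ester makes the β-carbon a better acceptor and supplies the second binding point, low temperature in a non-polar solvent slows the background reaction, and the six other phenol oxygens are capped. The ring A stereocentres lie beyond ring B and should neither help nor hinder the catalyst noticeably. Cold filtration removes the amine before retro-addition can erode C2.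

Step 13
Reactants: 17 the protected 3-(tert-butoxycarbonyl)chromanone
Product: 20 guangsangon N, via heptaphenol tert-butyl ester 18 (not isolated), via heptaphenol keto acid 19 (not isolated)
Conditions: TsOH·H2O (10 equiv), MeOH/THF (5:1), Ar, 40 → 60 °C
Reagents that add atoms: none
Why: Acid-catalysed transacetalisation of the seven methoxymethyl ethers to the solvent, AAL1 cleavage of the tert-butyl ester and decarboxylation of the β-keto acid through its cyclic transition state. The medium stays acidic, so no phenoxide or enolate can reopen ring C, and methanol traps the oxocarbenium and tert-butyl cations before they alkylate the resorcinol rings.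

## Compound list

1 | 5-bromo-2,4-dihydroxybenzaldehyde | O=Cc1cc(Br)c(O)cc1O | starting material
2 | 5-bromo-2,4-bis(methoxymethoxy)benzaldehyde | O=Cc1cc(Br)c(OCOC)cc1OCOC | intermediate
3 | 2-methylbut-1-en-3-yne | CC(=C)C#C | starting material
4 | (E)-4,4,5,5-tetramethyl-2-(3-methylbuta-1,3-dien-1-yl)-1,3,2-dioxaborolane | CC(=C)/C=C/B1OC(C)(C)C(C)(C)O1 | intermediate
5 | 5-[(1E)-3-methylbuta-1,3-dien-1-yl]-2,4-bis(methoxymethoxy)benzaldehyde | O=Cc1cc(/C=C/C(C)=C)c(OCOC)cc1OCOC | intermediate
6 | 2,4-dihydroxyacetophenone | CC(=O)c1ccc(O)cc1O | starting material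
7 | 1-[2-hydroxy-4-(methoxymethoxy)phenyl]ethan-1-one | CC(=O)c1ccc(OCOC)cc1O | intermediate
8 | 2,4-dihydroxybenzaldehyde | O=Cc1ccc(O)cc1O | starting material
9 | 2,4-bis(methoxymethoxy)benzaldehyde | O=Cc1ccc(OCOC)cc1OCOC | intermediate
10 | (2E)-3-[2,4-bis(methoxymethoxy)phenyl]-1-[2-hydroxy-4-(methoxymethoxy)phenyl]prop-2-en-1-one | O=C(/C=C/c1ccc(OCOC)cc1OCOC)c1ccc(OCOC)cc1O | intermediate
11 | 5-{(1R,5S,6R)-5-[2,4-bis(methoxymethoxy)phenyl]-6-[2-hydroxy-4-(methoxymethoxy)benzoyl]-3-methylcyclohex-2-en-1-yl}-2,4-bis(methoxymethoxy)benzaldehyde | CC1=C[C@@H](c2cc(C=O)c(OCOC)cc2OCOC)[C@H](C(=O)c2ccc(OCOC)cc2O)[C@@H](c2ccc(OCOC)cc2OCOC)C1 | intermediate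
12 | 5-{(1R,5S,6R)-6-[2,4-bis(methoxymethoxy)benzoyl]-5-[2,4-bis(methoxymethoxy)phenyl]-3-methylcyclohex-2-en-1-yl}-2,4-bis(methoxymethoxy)benzaldehyde | CC1=C[C@@H](c2cc(C=O)c(OCOC)cc2OCOC)[C@H](C(=O)c2ccc(OCOC)cc2OCOC)[C@@H](c2ccc(OCOC)cc2OCOC)C1 | intermediate
13 | methyl 2,4-dihydroxybenzoate | COC(=O)c1ccc(O)cc1O | starting material
14 | methyl 2-hydroxy-4-(methoxymethoxy)benzoate | COC(=O)c1ccc(OCOC)cc1O | intermediate
15 | tert-butyl 3-[2-hydroxy-4-(methoxymethoxy)phenyl]-3-oxopropanoate | CC(C)(C)OC(=O)CC(=O)c1ccc(OCOC)cc1O | intermediate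
16 | tert-butyl (2E)-3-{5-[(1R,5S,6R)-6-[2,4-bis(methoxymethoxy)benzoyl]-5-[2,4-bis(methoxymethoxy)phenyl]-3-methylcyclohex-2-en-1-yl]-2,4-bis(methoxymethoxy)phenyl}-2-[2-hydroxy-4-(methoxymethoxy)benzoyl]prop-2-enoate | CC1=C[C@@H](c2cc(/C=C(/C(=O)OC(C)(C)C)C(=O)c3ccc(OCOC)cc3O)c(OCOC)cc2OCOC)[C@H](C(=O)c2ccc(OCOC)cc2OCOC)[C@@H](c2ccc(OCOC)cc2OCOC)C1 | intermediate
17 | tert-butyl (2S,3R)-2-{5-[(1R,5S,6R)-6-[2,4-bis(methoxymethoxy)benzoyl]-5-[2,4-bis(methoxymethoxy)phenyl]-3-methylcyclohex-2-en-1-yl]-2,4-bis(methoxymethoxy)phenyl}-7-(methoxymethoxy)-4-oxo-3,4-dihydro-2H-chromene-3-carboxylate | CC1=C[C@@H](c2cc([C@@H]3[C@@H](C(=O)OC(C)(C)C)C(=O)c4ccc(OCOC)cc4O3)c(OCOC)cc2OCOC)[C@H](C(=O)c2ccc(OCOC)cc2OCOC)[C@@H](c2ccc(OCOC)cc2OCOC)C1 | intermediate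
18 | tert-butyl (2S,3R)-2-{5-[(1R,5S,6R)-6-(2,4-dihydroxybenzoyl)-5-(2,4-dihydroxyphenyl)-3-methylcyclohex-2-en-1-yl]-2,4-dihydroxyphenyl}-7-hydroxy-4-oxo-3,4-dihydro-2H-chromene-3-carboxylate (not isolated) | CC1=C[C@@H](c2cc([C@@H]3[C@@H](C(=O)OC(C)(C)C)C(=O)c4ccc(O)cc4O3)c(O)cc2O)[C@H](C(=O)c2ccc(O)cc2O)[C@@H](c2ccc(O)cc2O)C1 | intermediate
19 | (2S,3R)-2-{5-[(1R,5S,6R)-6-(2,4-dihydroxybenzoyl)-5-(2,4-dihydroxyphenyl)-3-methylcyclohex-2-en-1-yl]-2,4-dihydroxyphenyl}-7-hydroxy-4-oxo-3,4-dihydro-2H-chromene-3-carboxylic acid (not isolated) | CC1=C[C@@H](c2cc([C@@H]3[C@@H](C(=O)O)C(=O)c4ccc(O)cc4O3)c(O)cc2O)[C@H](C(=O)c2ccc(O)cc2O)[C@@H](c2ccc(O)cc2O)C1 | intermediate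
20 | guangsangon N, (2S)-2-{5-[(1R,5S,6R)-6-(2,4-dihydroxybenzoyl)-5-(2,4-dihydroxyphenyl)-3-methylcyclohex-2-en-1-yl]-2,4-dihydroxyphenyl}-7-hydroxy-2,3-dihydro-4H-chromen-4-one | CC1=C[C@@H](c2cc([C@@H]3CC(=O)c4ccc(O)cc4O3)c(O)cc2O)[C@H](C(=O)c2ccc(O)cc2O)[C@@H](c2ccc(O)cc2O)C1 | target

## Step count and least certain steps

Total: 13 steps. Longest linear sequence: 7 steps (steps 1, 3, 7, 8, 11, 12, 13).

**Step 12 (key step).** The likeliest failure is poor face selectivity. The 2,4-dialkoxyaryl group makes the β-carbon a weaker acceptor and the adduct a better substrate for retro-addition than simple aryl cases, so uncatalysed closure and reversible opening can both dilute catalyst control. Fallback: give up catalyst control and use the ring A stereocentres as a resolving handle. From 12, Claisen–Schmidt condensation with 7 (KOH, EtOH) would give the 2'-hydroxychalcone of the core F1. NaOAc in refluxing EtOH equilibrates it with the chromanone as two C2 epimers, the (2S)-heptakis(methoxymethyl) ether F2 and the (2R)-epimer F3. These are diastereomers and would be separated by preparative HPLC, with F3 returned to the equilibration. F2 is deprotected with HCl in MeOH at 25 °C and rejoins the route at 20.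

**Step 7.** The risks are insufficient exo preference or face selectivity, and a slow reaction of the electron-rich chalcone that lets the diene dimerise; the formyl group of 5 may also compete for boron. Fallback: resolve instead of induce. From 10 and 5, the same cycloaddition is promoted by the achiral borate from 2,2'-biphenol, BH3·THF and AcOH. The all-trans racemate (11 together with its mirror image ent-11 F4) is purified on silica and protected as in step 8 to 12 and its mirror image ent-12 F5. The two are separated by preparative chromatography on an amylose-carbamate chiral stationary phase, and 12 rejoins the route before step 11.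

**Step 11.** The risk is premature, uncontrolled ring closure: once the alkylidene forms, piperidinium acetate can also catalyse phenol addition and fix C2 without control; the electron-rich aldehyde condenses slowly, which lengthens the exposure. Fallback: mask the nucleophile. From 15, TBSCl and imidazole in DMF give the silyl ether F6. Its Knoevenagel condensation with 12 gives the silyl-protected alkylidene F7, which cannot cyclise. HF·pyridine in THF at 0 °C then frees the phenol under acidic conditions and delivers 16.

**Step 13.** Three things can go wrong in hot protic acid: epimerisation at C2 by benzylic ionisation (assisted by the ring B oxygens), addition of a ring B phenol across C1=C2, and slow tert-butyl cleavage with esterification of 19 by the solvent. Fallback: decouple ester removal from ether removal with an ester that leaves under zerovalent palladium. From 14, Claisen condensation with the lithium enolate of allyl acetate gives the allyl keto ester F8. Condensation with 12 as in step 11 gives the allyl alkylidene F9, and the closure of step 12 gives the allyl chromanone-3-carboxylate F10, at the price of a smaller ester in the key step. Pd(PPh3)4 with HCO2H/Et3N in THF at 25 °C removes the allyl group and the keto acid decarboxylates to F2, the heptakis(methoxymethyl) ether described under step 12. HCl in MeOH at 25 °C then gives 20.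

## Further compounds

F1 | step 12 | (2E)-3-{5-[(1R,5S,6R)-6-[2,4-bis(methoxymethoxy)benzoyl]-5-[2,4-bis(methoxymethoxy)phenyl]-3-methylcyclohex-2-en-1-yl]-2,4-bis(methoxymethoxy)phenyl}-1-[2-hydroxy-4-(methoxymethoxy)phenyl]prop-2-en-1-one | CC1=C[C@@H](c2cc(/C=C/C(=O)c3ccc(OCOC)cc3O)c(OCOC)cc2OCOC)[C@H](C(=O)c2ccc(OCOC)cc2OCOC)[C@@H](c2ccc(OCOC)cc2OCOC)C1
F2 | step 12 | (2S)-2-{5-[(1R,5S,6R)-6-[2,4-bis(methoxymethoxy)benzoyl]-5-[2,4-bis(methoxymethoxy)phenyl]-3-methylcyclohex-2-en-1-yl]-2,4-bis(methoxymethoxy)phenyl}-7-(methoxymethoxy)-2,3-dihydro-4H-chromen-4-one | CC1=C[C@@H](c2cc([C@@H]3CC(=O)c4ccc(OCOC)cc4O3)c(OCOC)cc2OCOC)[C@H](C(=O)c2ccc(OCOC)cc2OCOC)[C@@H](c2ccc(OCOC)cc2OCOC)C1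
F3 | step 12 | (2R)-epimer of F2 | CC1=C[C@@H](c2cc([C@H]3CC(=O)c4ccc(OCOC)cc4O3)c(OCOC)cc2OCOC)[C@H](C(=O)c2ccc(OCOC)cc2OCOC)[C@@H](c2ccc(OCOC)cc2OCOC)C1
F4 | step 7 | ent-11, 5-{(1S,5R,6S)-5-[2,4-bis(methoxymethoxy)phenyl]-6-[2-hydroxy-4-(methoxymethoxy)benzoyl]-3-methylcyclohex-2-en-1-yl}-2,4-bis(methoxymethoxy)benzaldehyde | CC1=C[C@H](c2cc(C=O)c(OCOC)cc2OCOC)[C@@H](C(=O)c2ccc(OCOC)cc2O)[C@H](c2ccc(OCOC)cc2OCOC)C1
F5 | step 7 | ent-12, 5-{(1S,5R,6S)-6-[2,4-bis(methoxymethoxy)benzoyl]-5-[2,4-bis(methoxymethoxy)phenyl]-3-methylcyclohex-2-en-1-yl}-2,4-bis(methoxymethoxy)benzaldehyde | CC1=C[C@H](c2cc(C=O)c(OCOC)cc2OCOC)[C@@H](C(=O)c2ccc(OCOC)cc2OCOC)[C@H](c2ccc(OCOC)cc2OCOC)C1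
F6 | step 11 | tert-butyl 3-[2-(tert-butyldimethylsilyloxy)-4-(methoxymethoxy)phenyl]-3-oxopropanoate | CC(C)(C)OC(=O)CC(=O)c1ccc(OCOC)cc1O[Si](C)(C)C(C)(C)C
F7 | step 11 | tert-butyl (2E)-3-{5-[(1R,5S,6R)-6-[2,4-bis(methoxymethoxy)benzoyl]-5-[2,4-bis(methoxymethoxy)phenyl]-3-methylcyclohex-2-en-1-yl]-2,4-bis(methoxymethoxy)phenyl}-2-[2-(tert-butyldimethylsilyloxy)-4-(methoxymethoxy)benzoyl]prop-2-enoate | CC1=C[C@@H](c2cc(/C=C(/C(=O)OC(C)(C)C)C(=O)c3ccc(OCOC)cc3O[Si](C)(C)C(C)(C)C)c(OCOC)cc2OCOC)[C@H](C(=O)c2ccc(OCOC)cc2OCOC)[C@@H](c2ccc(OCOC)cc2OCOC)C1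
F8 | step 13 | prop-2-en-1-yl 3-[2-hydroxy-4-(methoxymethoxy)phenyl]-3-oxopropanoate | C=CCOC(=O)CC(=O)c1ccc(OCOC)cc1O
F9 | step 13 | prop-2-en-1-yl (2E)-3-{5-[(1R,5S,6R)-6-[2,4-bis(methoxymethoxy)benzoyl]-5-[2,4-bis(methoxymethoxy)phenyl]-3-methylcyclohex-2-en-1-yl]-2,4-bis(methoxymethoxy)phenyl}-2-[2-hydroxy-4-(methoxymethoxy)benzoyl]prop-2-enoate | CC1=C[C@@H](c2cc(/C=C(/C(=O)OCC=C)C(=O)c3ccc(OCOC)cc3O)c(OCOC)cc2OCOC)[C@H](C(=O)c2ccc(OCOC)cc2OCOC)[C@@H](c2ccc(OCOC)cc2OCOC)C1
F10 | step 13 | prop-2-en-1-yl (2S,3R)-2-{5-[(1R,5S,6R)-6-[2,4-bis(methoxymethoxy)benzoyl]-5-[2,4-bis(methoxymethoxy)phenyl]-3-methylcyclohex-2-en-1-yl]-2,4-bis(methoxymethoxy)phenyl}-7-(methoxymethoxy)-4-oxo-3,4-dihydro-2H-chromene-3-carboxylate | CC1=C[C@@H](c2cc([C@@H]3[C@@H](C(=O)OCC=C)C(=O)c4ccc(OCOC)cc4O3)c(OCOC)cc2OCOC)[C@H](C(=O)c2ccc(OCOC)cc2OCOC)[C@@H](c2ccc(OCOC)cc2OCOC)C1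
A1 | alternative 1 | [2,4-bis(methoxymethoxy)phenyl]{(6R)-6-[2,4-bis(methoxymethoxy)phenyl]-4-methylcyclohexa-1,3-dien-1-yl}methanone | CC1=CC=C(C(=O)c2ccc(OCOC)cc2OCOC)[C@@H](c2ccc(OCOC)cc2OCOC)C1
A2 | alternative 1 | 3-[2,4-bis(methoxymethoxy)benzoyl]-6-methyl-2H-pyran-2-one | Cc1ccc(C(=O)c2ccc(OCOC)cc2OCOC)c(=O)o1
A3 | alternative 1 | 1-ethenyl-2,4-bis(methoxymethoxy)benzene | C=Cc1ccc(OCOC)cc1OCOC
A4 | alternative 2 | (5S)-5-[2,4-bis(methoxymethoxy)phenyl]-3-methylcyclohex-2-en-1-one | CC1=CC(=O)C[C@@H](c2ccc(OCOC)cc2OCOC)C1
A5 | alternative 2 | 3-[2,4-bis(methoxymethoxy)phenyl]cyclobutan-1-one | O=C1CC(c2ccc(OCOC)cc2OCOC)C1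
A6 | alternative 2 | propyne | CC#C
A7 | alternative 3 | [2,4-bis(benzyloxy)phenyl]{(1R,2R,6S)-2-[2,4-bis(benzyloxy)-5-bromophenyl]-6-[2,4-bis(benzyloxy)phenyl]-4-methylcyclohex-3-en-1-yl}methanone | CC1=C[C@@H](c2cc(Br)c(OCc3ccccc3)cc2OCc2ccccc2)[C@H](C(=O)c2ccc(OCc3ccccc3)cc2OCc2ccccc2)[C@@H](c2ccc(OCc3ccccc3)cc2OCc2ccccc2)C1
A8 | alternative 3 | 2,4-bis(benzyloxy)-5-bromobenzaldehyde | O=Cc1cc(Br)c(OCc2ccccc2)cc1OCc1ccccc1
A9 | alternative 3 | (1Z,3S,5Z)-1,3-bis[2,4-bis(benzyloxy)phenyl]-5-methyl-6-(trimethylsilyl)-1-(trimethylsilyloxy)hexa-1,5-diene | C[Si](C)(C)O/C(c1ccc(OCc2ccccc2)cc1OCc1ccccc1)=C\[C@@H](c1ccc(OCc2ccccc2)cc1OCc1ccccc1)C/C(C)=C\[Si](C)(C)C
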